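The cyclohexane ring is cut into a C3=C4 dienophile and a C5=C6–C1=C2 diene (ring C1 = methyl-bearing carbon, side chain C7–C11 on C4). One thermal Diels–Alder reaction of an (E)-β-angeloyloxy enone carrying the whole side chain with a 1-silyloxy-2-(allyloxycarbonyloxy)-3-methylbutadiene forms C4–C5 and C2–C3 and sets C3, C4 and C5. It exploits the O–C3–C4(C7)–C5–O segment: the C5 oxygen and the C1 methyl group steer the regiochemistry, the C7 ketone (later the exocyclic methylene) is the endo activator, and the hydrogen-bonded C8 carbinol, from methyl (R)-glycidate, shields one face before Mitsunobu angeloylation inverts it. The enol carbonate then gives the enone for reduction and directed epoxidation.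

Key step: step 8

Remark on names: locants follow the target in a bisabolane-type numbering: ring C1 (bearing methyl C15) to C6, C7 on C4, then C8–C11, and C14 is the methylene carbon on C7. Compounds with a C7 ketone lack C14 and are named as 14-nor. Angeloyl = (2Z)-2-methylbut-2-enoyl, TBS = tert-butyldimethylsilyl, PMB = 4-methoxybenzyl.

Assumption: compounds 1, 5 and 7, the Grignard reagents and the D-fructose-derived ketone of step 14 are taken as commercial.

Step 1
Reactants: 1 methyl (2R)-oxirane-2-carboxylate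
Product: 2 methyl (2R)-2-hydroxy-5-methylhex-4-enoate
Conditions: 2-methylprop-1-enylmagnesium bromide (1.3 equiv), CuI (10 mol%), THF, −40 °C; aq. NH4Cl
Reagents that add atoms: 2-methylprop-1-enylmagnesium bromide, CC(C)=C[Mg]Br
Why: Copper-catalysed Grignard opening of the glycidic ester (SN2 at the unsubstituted C3) should give the α-hydroxy ester, and the carbinol carbon (the future C8) is not touched and stays (R).

Step 2
Reactants: 2 methyl (2R)-2-hydroxy-5-methylhex-4-enoate
Product: 3 (2R)-2-hydroxy-N-methoxy-N,5-dimethylhex-4-enamide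
Conditions: MeNHOMe·HCl (1.6 equiv), iPrMgCl (4.3 equiv), THF, −20 → 0 °C
Reagents that add atoms: N,O-dimethylhydroxylamine hydrochloride, CNOC.Cl
Why: Aminolysis of the methyl ester by the magnesium amide (Weinreb amide formation) should proceed with the carbinol carried as its magnesium alkoxide and without enolisation of the stereocentre.

Step 3
Reactants: 3 (2R)-2-hydroxy-N-methoxy-N,5-dimethylhex-4-enamide
Product: 4 (4R)-4-hydroxy-7-methyloct-6-en-1-yn-3-one
Conditions: ethynylmagnesium bromide (3 equiv), THF, 0 °C; aq. NH4Cl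
Reagents that add atoms: ethynylmagnesium bromide, C#C[Mg]Br
Why: Weinreb ketone synthesis, in which the N-methoxy-N-methylamide stops the Grignard addition at the ketone stage, should give the terminal ynone.

Step 4
Reactants: 4 (4R)-4-hydroxy-7-methyloct-6-en-1-yn-3-one, 5 angelic acid [(2Z)-2-methylbut-2-enoic acid]
Product: 6 (1E,4R)-4-hydroxy-7-methyl-3-oxoocta-1,6-dien-1-yl (2Z)-2-methylbut-2-enoate
Conditions: N-methylmorpholine (10 mol%), 5 (1.5 equiv), CH2Cl2, 0 °C → rt
Reagents that add atoms: none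
Why: Amine-catalysed conjugate addition of the carboxylic acid to the terminal ynone should give the thermodynamically preferred (E)-β-acyloxy enone, while the acidic medium holds back 5-endo attack of the free carbinol and Z→E isomerisation of the angelate.

Step 5
Reactants: 7 2-[(tert-butyldimethylsilyl)oxy]acetaldehyde
Product: 8 rac-1-[(tert-butyldimethylsilyl)oxy]-3-methylbut-3-en-2-ol
Conditions: isopropenylmagnesium bromide (1.2 equiv), THF, −78 → 0 °C; aq. NH4Cl
Reagents that add atoms: isopropenylmagnesium bromide, CC(=C)[Mg]Br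
Why: Grignard addition to the aldehyde; the racemate is used because the new carbinol centre is removed in step 6.

Step 6
Reactants: 8 rac-1-[(tert-butyldimethylsilyl)oxy]-3-methylbut-3-en-2-ol
Product: 9 1-[(tert-butyldimethylsilyl)oxy]-3-methylbut-3-en-2-one
Conditions: Dess–Martin periodinane (1.3 equiv), CH2Cl2, 0 °C → rt
Reagents that add atoms: none
Why: Dess–Martin oxidation should convert the allylic alcohol into the enone under near-neutral conditions that keep the silyl ether.

Step 7
Reactants: 9 1-[(tert-butyldimethylsilyl)oxy]-3-methylbut-3-en-2-one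
Product: 11 (1Z)-1-[(tert-butyldimethylsilyl)oxy]-3-methylbuta-1,3-dien-2-yl prop-2-en-1-yl carbonate, via sodium enolate 10 (not isolated)
Conditions: NaN(SiMe3)2 (1.1 equiv), THF, −78 °C; then allyl chloroformate (1.2 equiv), −78 → −40 °C
Reagents that add atoms: allyl chloroformate, C=CCOC(=O)Cl
Why: Kinetic deprotonation at the only α-CH2 should give the (Z)-enolate (silyloxy group cis to the enolate oxygen), and O-acylation by the chloroformate (enol carbonate formation) fixes a diene whose silyloxy group sits in the outside position.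

Step 8
Reactants: 6 (1E,4R)-4-hydroxy-7-methyl-3-oxoocta-1,6-dien-1-yl (2Z)-2-methylbut-2-enoate, 11 (1Z)-1-[(tert-butyldimethylsilyl)oxy]-3-methylbuta-1,3-dien-2-yl prop-2-en-1-yl carbonate
Product: 12 (3S,4R,5R,8R)-3-angeloyloxy-6-(allyloxycarbonyloxy)-5-[(tert-butyldimethylsilyl)oxy]-8-hydroxy-14-norbisabola-1(6),10-dien-7-one
Conditions: 11 (2 equiv), toluene, 2,6-di-tert-butyl-4-methylphenol (1 mol%), 60 °C
Reagents that add atoms: none
Why: Concerted suprafacial [4+2] cycloaddition of the electron-rich diene 11 to the hydrogen-bond-activated enone 6; the closest known type is the thermal Diels–Alder reaction of 1-silyloxydienes with α'-hydroxy enones. The only ring closed is the cyclohexene, formed intermolecularly in the 4+2 mode through an endo transition state in which C5 bonds to C4 and C2 to C3. C3 is set by the (E) geometry of the dienophile (C3–O trans to C7), C5 by the outside silyloxy group of the (Z)-enol ether together with the endo C7 carbonyl (C5–O cis to C7), and C4 by the diene face. That face is chosen by C8: the (R)-carbinol hydrogen bonds to the C7 carbonyl, the s-cis enone lies in the plane of this five-membered chelate, and the diene should add anti to the C9 chain. Regioselectivity is needed and should come from the strong 1-donor on C5 and the C1 methyl group, which put the largest HOMO coefficient on C2 for bonding to the enone β-carbon C3, while the weakly donating enol carbonate on C6 cannot reverse this. Chemoselectivity is secured because the trisubstituted, unactivated angelate and prenyl alkenes do not compete as dienophiles.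

Step 9
Reactants: 12 (3S,4R,5R,8R)-3-angeloyloxy-6-(allyloxycarbonyloxy)-5-[(tert-butyldimethylsilyl)oxy]-8-hydroxy-14-norbisabola-1(6),10-dien-7-one, 5 angelic acid
Product: 13 (3S,4R,5R,8S)-3,8-bis(angeloyloxy)-6-(allyloxycarbonyloxy)-5-[(tert-butyldimethylsilyl)oxy]-14-norbisabola-1(6),10-dien-7-one
Conditions: PPh3 (1.5 equiv), diisopropyl azodicarboxylate (1.5 equiv), 5 (1.5 equiv), toluene, 0 °C → rt
Reagents that add atoms: none
Why: Mitsunobu esterification, an SN2 displacement at the activated α-keto carbinol carbon, should invert C8 from (R) to the (S) configuration of the target and install the second angelate without Z/E isomerisation.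

Step 10
Reactants: 13 (3S,4R,5R,8S)-3,8-bis(angeloyloxy)-6-(allyloxycarbonyloxy)-5-[(tert-butyldimethylsilyl)oxy]-14-norbisabola-1(6),10-dien-7-one
Product: 14 (3S,4R,5R,8S)-3,8-bis(angeloyloxy)-6-(allyloxycarbonyloxy)-5-[(tert-butyldimethylsilyl)oxy]bisabola-1(6),7(14),10-triene
Conditions: Cp2Ti(μ-Cl)(μ-CH2)AlMe2 (Tebbe reagent, 1.2 equiv), pyridine (0.1 equiv), THF/toluene, −40 → 0 °C; aq. NaHCO3
Reagents that add atoms: Tebbe reagent Cp2Ti(μ-Cl)(μ-CH2)AlMe2, C[Al](C)C[Ti](Cl)(C1C=CC=C1)C1C=CC=C1
Why: Tebbe methylenation is non-basic, so the epimerisable C4 and C8 centres and the β-acyloxy ketone should survive, and at low temperature the only ketone (C6 is still masked as the enol carbonate) reacts much faster than the esters and the carbonate.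

Step 11
Reactants: 14 (3S,4R,5R,8S)-3,8-bis(angeloyloxy)-6-(allyloxycarbonyloxy)-5-[(tert-butyldimethylsilyl)oxy]bisabola-1(6),7(14),10-triene
Product: 15 (3S,4R,5R,8S)-3,8-bis(angeloyloxy)-5-[(tert-butyldimethylsilyl)oxy]bisabola-1,7(14),10-trien-6-one
Conditions: Pd(OAc)2 (5 mol%), 1,2-bis(diphenylphosphino)ethane (5 mol%), MeCN, 80 °C
Reagents that add atoms: none
Why: Palladium-catalysed decarboxylative dehydrogenation of the allyl enol carbonate (Tsuji–Saegusa type) should give the 2-methyl enone by oxidative addition of zerovalent palladium, loss of CO2 and β-hydride elimination from the regiodefined C1 palladium enolate toward C2–H, the allyl carbonate ionising far faster than the hindered allylic angelate at C8.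

Step 12
Reactants: 15 (3S,4R,5R,8S)-3,8-bis(angeloyloxy)-5-[(tert-butyldimethylsilyl)oxy]bisabola-1,7(14),10-trien-6-one
Product: 16 (3S,4S,5R,8S)-3,8-bis(angeloyloxy)-5-hydroxybisabola-1,7(14),10-trien-6-one
Conditions: HF·pyridine, pyridine, THF, 0 °C → rt
Reagents that add atoms: none
Why: Fluoride cleavage of the secondary silyl ether under buffered, weakly acidic conditions should leave the esters and the configuration of the α-ketol untouched.

Step 13
Reactants: 16 (3S,4S,5R,8S)-3,8-bis(angeloyloxy)-5-hydroxybisabola-1,7(14),10-trien-6-one, 5 angelic acid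
Product: 18 (3S,4R,5R,8S)-3,5,8-tris(angeloyloxy)bisabola-1,7(14),10-trien-6-one, via mixed anhydride 17 (not isolated)
Conditions: 5 (3 equiv), 2,4,6-trichlorobenzoyl chloride (3 equiv), Et3N (3.3 equiv), toluene, rt; then 16, 45 °C
Reagents that add atoms: none
Why: Yamaguchi-type mixed-anhydride acylation without a nucleophilic catalyst is the usual way to form angelates without isomerisation to tiglates, and C5 keeps its configuration because only the O–H bond reacts.

Step 14
Reactants: 18 (3S,4R,5R,8S)-3,5,8-tris(angeloyloxy)bisabola-1,7(14),10-trien-6-one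
Product: 19 (3S,4R,5R,8S,10R)-3,5,8-tris(angeloyloxy)-10,11-epoxybisabola-1,7(14)-dien-6-one
Conditions: D-fructose-derived Shi ketone (0.3 equiv), KHSO5 (as Oxone, 2KHSO5·KHSO4·K2SO4, 1.4 equiv), K2CO3, Bu4NHSO4 (5 mol%), MeCN/dimethoxymethane/aq. Na2B4O7–Na2EDTA buffer (pH 10.5), 0 °C
Reagents that add atoms: potassium peroxymonosulfate KHSO5, [K+].[O-]S(=O)(=O)OO
Why: Shi asymmetric epoxidation should touch only the electron-rich trisubstituted C10=C11 alkene (the enone, the angelates and the C7=C14 alkene next to an allylic ester are electron-poor or poor substrates), and the D-fructose-derived dioxirane delivers oxygen through the spiro transition state to the face that gives (10R).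

Step 15
Reactants: 19 (3S,4R,5R,8S,10R)-3,5,8-tris(angeloyloxy)-10,11-epoxybisabola-1,7(14)-dien-6-one
Product: 20 (3S,4R,5R,6S,8S,10R)-3,5,8-tris(angeloyloxy)-10,11-epoxybisabola-1,7(14)-dien-6-ol
Conditions: NaBH4 (1.2 equiv), CeCl3·7H2O (1.2 equiv), MeOH, −78 °C; AcOH quench at −78 °C
Reagents that add atoms: none
Why: Luche 1,2-reduction: in the half-chair with the C4 chain and the C3 ester pseudo-equatorial the C5 angelate is axial, so hydride should add to C6 anti to this axial α-acyloxy group and give the C6 alcohol cis to C5–O, while the low temperature and acidic quench suppress acyl migration.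

Step 16
Reactants: 20 (3S,4R,5R,6S,8S,10R)-3,5,8-tris(angeloyloxy)-10,11-epoxybisabola-1,7(14)-dien-6-ol
Product: 21 (1R,2S,3R,4S,5R,6R,8S,10R)-3,5,8-tris(angeloyloxy)-1,2:10,11-diepoxybisabol-7(14)-en-6-ol (CNP0147918.1)
Conditions: VO(acac)2 (5 mol%), tert-butyl hydroperoxide (in decane, 1.5 equiv), CH2Cl2, 0 °C → rt
Reagents that add atoms: tert-butyl hydroperoxide, CC(C)(C)OO
Why: Hydroxyl-directed epoxidation through the vanadium alkoxide–peroxide complex should deliver oxygen to the C1=C2 face syn to the C6 hydroxyl (and anti to the C3 ester), giving the (1R,2S) epoxide, while the other alkenes have no free allylic hydroxyl and stay intact.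

Compound list
1 | methyl (2R)-oxirane-2-carboxylate | COC(=O)[C@H]1CO1 | starting material
2 | methyl (2R)-2-hydroxy-5-methylhex-4-enoate | COC(=O)[C@@H](CC=C(C)C)O | intermediate
3 | (2R)-2-hydroxy-N-methoxy-N,5-dimethylhex-4-enamide | CON(C)C(=O)[C@@H](CC=C(C)C)O | intermediate
4 | (4R)-4-hydroxy-7-methyloct-6-en-1-yn-3-one | C#CC(=O)[C@@H](CC=C(C)C)O | intermediate
5 | angelic acid, (2Z)-2-methylbut-2-enoic acid | C/C=C(/C)C(=O)O | starting material
6 | (1E,4R)-4-hydroxy-7-methyl-3-oxoocta-1,6-dien-1-yl (2Z)-2-methylbut-2-enoate | O=C(/C=C/OC(=O)/C(C)=C\C)[C@@H](CC=C(C)C)O | intermediate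
7 | 2-[(tert-butyldimethylsilyl)oxy]acetaldehyde | O=CCO[Si](C)(C)C(C)(C)C | starting material
8 | rac-1-[(tert-butyldimethylsilyl)oxy]-3-methylbut-3-en-2-ol | C=C(C)C(O)CO[Si](C)(C)C(C)(C)C | intermediate
9 | 1-[(tert-butyldimethylsilyl)oxy]-3-methylbut-3-en-2-one | C=C(C)C(=O)CO[Si](C)(C)C(C)(C)C | intermediate
10 | sodium (1Z)-1-[(tert-butyldimethylsilyl)oxy]-3-methylbuta-1,3-dien-2-olate | C=C(C)/C([O-])=C/O[Si](C)(C)C(C)(C)C.[Na+] | intermediate
11 | (1Z)-1-[(tert-butyldimethylsilyl)oxy]-3-methylbuta-1,3-dien-2-yl prop-2-en-1-yl carbonate | C=C(C)/C(OC(=O)OCC=C)=C/O[Si](C)(C)C(C)(C)C | intermediate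
12 | (3S,4R,5R,8R)-3-angeloyloxy-6-(allyloxycarbonyloxy)-5-[(tert-butyldimethylsilyl)oxy]-8-hydroxy-14-norbisabola-1(6),10-dien-7-one | O=C([C@H]1[C@@H](O[Si](C)(C)C(C)(C)C)C(OC(=O)OCC=C)=C(C)C[C@@H]1OC(=O)/C(C)=C\C)[C@@H](CC=C(C)C)O | intermediate
13 | (3S,4R,5R,8S)-3,8-bis(angeloyloxy)-6-(allyloxycarbonyloxy)-5-[(tert-butyldimethylsilyl)oxy]-14-norbisabola-1(6),10-dien-7-one | O=C([C@H]1[C@@H](O[Si](C)(C)C(C)(C)C)C(OC(=O)OCC=C)=C(C)C[C@@H]1OC(=O)/C(C)=C\C)[C@H](CC=C(C)C)OC(=O)/C(C)=C\C | intermediate
14 | (3S,4R,5R,8S)-3,8-bis(angeloyloxy)-6-(allyloxycarbonyloxy)-5-[(tert-butyldimethylsilyl)oxy]bisabola-1(6),7(14),10-triene | C=C([C@H]1[C@@H](O[Si](C)(C)C(C)(C)C)C(OC(=O)OCC=C)=C(C)C[C@@H]1OC(=O)/C(C)=C\C)[C@H](CC=C(C)C)OC(=O)/C(C)=C\C | intermediate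
15 | (3S,4R,5R,8S)-3,8-bis(angeloyloxy)-5-[(tert-butyldimethylsilyl)oxy]bisabola-1,7(14),10-trien-6-one | C=C([C@H]1[C@@H](O[Si](C)(C)C(C)(C)C)C(=O)C(C)=C[C@@H]1OC(=O)/C(C)=C\C)[C@H](CC=C(C)C)OC(=O)/C(C)=C\C | intermediate
16 | (3S,4S,5R,8S)-3,8-bis(angeloyloxy)-5-hydroxybisabola-1,7(14),10-trien-6-one | C=C([C@H]1[C@@H](O)C(=O)C(C)=C[C@@H]1OC(=O)/C(C)=C\C)[C@H](CC=C(C)C)OC(=O)/C(C)=C\C | intermediate
17 | (2Z)-2-methylbut-2-enoic 2,4,6-trichlorobenzoic anhydride | C/C=C(/C)C(=O)OC(=O)c1c(Cl)cc(Cl)cc1Cl | intermediate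
18 | (3S,4R,5R,8S)-3,5,8-tris(angeloyloxy)bisabola-1,7(14),10-trien-6-one | C=C([C@H]1[C@@H](OC(=O)/C(C)=C\C)C(=O)C(C)=C[C@@H]1OC(=O)/C(C)=C\C)[C@H](CC=C(C)C)OC(=O)/C(C)=C\C | intermediate
19 | (3S,4R,5R,8S,10R)-3,5,8-tris(angeloyloxy)-10,11-epoxybisabola-1,7(14)-dien-6-one | C=C([C@H]1[C@@H](OC(=O)/C(C)=C\C)C(=O)C(C)=C[C@@H]1OC(=O)/C(C)=C\C)[C@H](C[C@H]1OC1(C)C)OC(=O)/C(C)=C\C | intermediate
20 | (3S,4R,5R,6S,8S,10R)-3,5,8-tris(angeloyloxy)-10,11-epoxybisabola-1,7(14)-dien-6-ol | C=C([C@H]1[C@@H](OC(=O)/C(C)=C\C)[C@@H](O)C(C)=C[C@@H]1OC(=O)/C(C)=C\C)[C@H](C[C@H]1OC1(C)C)OC(=O)/C(C)=C\C | intermediate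
21 | (1R,2S,3R,4S,5R,6R,8S,10R)-3,5,8-tris(angeloyloxy)-1,2:10,11-diepoxybisabol-7(14)-en-6-ol (CNP0147918.1) | C=C([C@H]1[C@@H](OC(=O)/C(C)=C\C)[C@@H](O)[C@@]2(C)O[C@H]2[C@@H]1OC(=O)/C(C)=C\C)[C@H](C[C@H]1OC1(C)C)OC(=O)/C(C)=C\C | target

Total step count: 16. Longest linear sequence: 13 steps (steps 1–4, then 8–16); steps 5–7 make the diene in a side branch.

Steps most likely to fail, each with a fallback:

Step 8. The small hydrogen-bonded carbinol may discriminate the two enone faces only partly, the cycloaddition may be slow, and 6 may be lost by 5-endo cyclisation of its free hydroxyl with expulsion of angelate. The fallback sets out from 3 and comes back at 12, and it also keeps the carbinol masked through the ynone stage. Amide 3 would be O-alkylated with 4-methoxybenzyl 2,2,2-trichloroacetimidate (cat. camphorsulfonic acid, CH2Cl2) to (2R)-N-methoxy-2-[(4-methoxybenzyl)oxy]-N,5-dimethylhex-4-enamide F1. Ethynylmagnesium bromide would then give (4R)-4-[(4-methoxybenzyl)oxy]-7-methyloct-6-en-1-yn-3-one F2, and addition of 5 as in step 4 would give the (E)-β-angeloyloxy enone PMB ether F3. The cycloaddition with 11 would be run under chelate control (MgBr2·OEt2, CH2Cl2, −60 → −30 °C), with magnesium bridging the C7 carbonyl and the C8 ether oxygen so that the same face is shielded, to give the 8-O-PMB cycloadduct F4. DDQ (CH2Cl2/pH 7 buffer) would then free the carbinol and return to 12.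

Step 11. Zerovalent palladium may ionise the allylic angelate at C8 (allylic transposition or loss of configuration), or the palladium enolate may be C-allylated instead of undergoing β-hydride elimination. The fallback sets out from 12 and comes back at 15 by changing the order, so that no allylic ester is present in the palladium step. Hydroxy ketone 12 would be methylenated with excess Cp2Ti(μ-Cl)(μ-CH2)AlMe2 to (3S,4R,5R,8R)-3-angeloyloxy-6-(allyloxycarbonyloxy)-5-[(tert-butyldimethylsilyl)oxy]bisabola-1(6),7(14),10-trien-8-ol F5. The decarboxylative dehydrogenation (Pd(OAc)2, 1,2-bis(diphenylphosphino)ethane, MeCN, 80 °C) would then give (3S,4R,5R,8R)-3-angeloyloxy-5-[(tert-butyldimethylsilyl)oxy]-8-hydroxybisabola-1,7(14),10-trien-6-one F6, whose free allylic alcohol is not ionised. Mitsunobu reaction of F6 with 5 (PPh3, diisopropyl azodicarboxylate) would invert and esterify C8 and give 15.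

Step 13. The hindered acylation needs warming in the presence of base, so the α-ketol may enolise (epimerisation at C5 or drift to the diosphenol) and the angelate may isomerise to the tiglate. The fallback sets out from 16 and comes back at 18 by building the angelate on the oxygen in two mild steps. Alcohol 16 would be acylated at 0 °C with 2-[bis(2,2,2-trifluoroethoxy)phosphoryl]propanoic acid (N,N'-dicyclohexylcarbodiimide, cat. 4-dimethylaminopyridine, CH2Cl2) to the 5-O-[2-(bis(2,2,2-trifluoroethoxy)phosphoryl)propanoyl] ester F7 (mixture at the phosphonate carbon). Still–Gennari olefination with acetaldehyde (KN(SiMe3)2, 18-crown-6, THF, −78 °C) should then form the (Z)-2-methylbut-2-enoate and give 18.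

Further compounds
F1 | step 8 | (2R)-N-methoxy-2-[(4-methoxybenzyl)oxy]-N,5-dimethylhex-4-enamide | CON(C)C(=O)[C@@H](CC=C(C)C)OCc1ccc(OC)cc1
F2 | step 8 | (4R)-4-[(4-methoxybenzyl)oxy]-7-methyloct-6-en-1-yn-3-one | C#CC(=O)[C@@H](CC=C(C)C)OCc1ccc(OC)cc1
F3 | step 8 | (1E,4R)-4-[(4-methoxybenzyl)oxy]-7-methyl-3-oxoocta-1,6-dien-1-yl (2Z)-2-methylbut-2-enoate | O=C(/C=C/OC(=O)/C(C)=C\C)[C@@H](CC=C(C)C)OCc1ccc(OC)cc1
F4 | step 8 | (3S,4R,5R,8R)-3-angeloyloxy-6-(allyloxycarbonyloxy)-5-[(tert-butyldimethylsilyl)oxy]-8-[(4-methoxybenzyl)oxy]-14-norbisabola-1(6),10-dien-7-one | O=C([C@H]1[C@@H](O[Si](C)(C)C(C)(C)C)C(OC(=O)OCC=C)=C(C)C[C@@H]1OC(=O)/C(C)=C\C)[C@@H](CC=C(C)C)OCc1ccc(OC)cc1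
F5 | step 11 | (3S,4R,5R,8R)-3-angeloyloxy-6-(allyloxycarbonyloxy)-5-[(tert-butyldimethylsilyl)oxy]bisabola-1(6),7(14),10-trien-8-ol | C=C([C@H]1[C@@H](O[Si](C)(C)C(C)(C)C)C(OC(=O)OCC=C)=C(C)C[C@@H]1OC(=O)/C(C)=C\C)[C@@H](CC=C(C)C)O
F6 | step 11 | (3S,4R,5R,8R)-3-angeloyloxy-5-[(tert-butyldimethylsilyl)oxy]-8-hydroxybisabola-1,7(14),10-trien-6-one | C=C([C@H]1[C@@H](O[Si](C)(C)C(C)(C)C)C(=O)C(C)=C[C@@H]1OC(=O)/C(C)=C\C)[C@@H](CC=C(C)C)O
F7 | step 13 | (3S,4R,5R,8S)-3,8-bis(angeloyloxy)-5-{2-[bis(2,2,2-trifluoroethoxy)phosphoryl]propanoyloxy}bisabola-1,7(14),10-trien-6-one | C=C([C@H]1[C@@H](OC(=O)C(C)P(=O)(OCC(F)(F)F)OCC(F)(F)F)C(=O)C(C)=C[C@@H]1OC(=O)/C(C)=C\C)[C@H](CC=C(C)C)OC(=O)/C(C)=C\C
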